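## Retrosynthetic overview

1. C3–OBz bond: the target comes from the all-cis 2β,3β-epoxy-1β,4β-diol and benzoic acid by anti opening at C3 (last step).
2. C4–H bond: the epoxy diol comes from the 2β,3β-epoxy enone by 1,2-reduction anti to the oxirane.
3. Key step: the epoxy enone comes from an achiral p-quinol by amine-catalysed desymmetrizing nucleophilic epoxidation with H2O2, which sets C1, C2 and C3 together.
4. The p-quinol comes from 4-hydroxybenzyl benzoate by oxidative dearomatization with water, and that ester from 4-hydroxybenzyl alcohol and benzoic acid.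
5. Rings: the carbocycle is the benzene ring of the phenol and is never built. The oxirane is the only ring formed (third step) and is opened in the last step.

Assumption: locants C1–C6 and α/β follow the target name in all intermediates (β = face of the C1-OH), and the route is written for the cinchona amine pseudoenantiomer that gives the sense needed here, which is checked by the rotation of 5.

## Route

Step 1
Reactants: 1 4-hydroxybenzyl alcohol; 2 benzoic acid
Product: 3 4-hydroxybenzyl benzoate
Conditions: PPh3 (1.1 equiv), DIAD (1.1 equiv), THF, 0 °C to rt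
Reagents that add atoms: benzoic acid (2), O=C(O)c1ccccc1
Why: Mitsunobu esterification, in which only the benzylic OH is activated as an oxyphosphonium leaving group and benzoic acid (pKa about 4) outcompetes the phenol (pKa about 10) as pronucleophile, so the phenol stays free and no stereocenter is involved.

Step 2
Reactants: 3 4-hydroxybenzyl benzoate
Product: 4 (1-hydroxy-4-oxocyclohexa-2,5-dien-1-yl)methyl benzoate (achiral p-quinol)
Conditions: PhI(OAc)2 (1.1 equiv), MeCN/H2O 3:1, 0 °C
Reagents that add atoms: water, O
Why: Oxidative dearomatization of a para-substituted phenol by a trivalent iodine reagent, in which ligand exchange at iodine, attack of water at the substituted para carbon and loss of PhI give the p-quinol, which has a mirror plane through C1 and C4, while the neutral to acidic medium avoids 1,6-elimination of benzoate from the phenolate.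

Step 3
Reactants: 4 (1-hydroxy-4-oxocyclohexa-2,5-dien-1-yl)methyl benzoate
Product: 5 [(1S,2S,6R)-2-hydroxy-5-oxo-7-oxabicyclo[4.1.0]hept-3-en-2-yl]methyl benzoate (target locants: 1S,2S,3R; 2β,3β-oxirane cis to the C1-OH, C4 ketone, C5=C6 alkene)
Conditions: 9-amino-9-deoxy-epi-quinine or 9-amino-9-deoxy-epi-quinidine (10 mol %, the pseudoenantiomer that leads to 5), CF3CO2H (20 mol %), 50% aq H2O2 (1.3 equiv), dioxane, 30 °C
Reagents that add atoms: hydrogen peroxide, OO
Why: Proposed new method: a catalytic desymmetrizing Weitz–Scheffer epoxidation of a cross-conjugated p-quinol under iminium activation, in which reversible condensation of the primary amine with the C4 carbonyl places the protonated quinuclidine beside one or the other enantiotopic C=C, the H2O2 bound there adds to the nearby β-carbon (C2) from the one face the catalyst allows, and C3 then closes the oxirane on the O–O bond with loss of water; catalyst control therefore permits only two of the four mono-epoxides (one syn and one anti to the C1-OH, on opposite alkenes), the innate preference of p-quinols for peroxide attack on the face of the small, hydrogen-bonding tertiary OH leaves the 2β,3β-epoxide, so that C1 (by desymmetrization), C2 and C3 are fixed in one event, and the minor enantiomer is the matched substrate for a second epoxidation and is removed as bis-epoxide; the closest known reaction types are the cinchona primary amine salt/H2O2 epoxidation of simple cyclic enones and the racemic OH-syn-selective alkaline epoxidation of p-quinols, neither of which, to my knowledge, has been used to desymmetrize a 4-hydroxycyclohexa-2,5-dienone.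

Step 4
Reactants: 5 [(1S,2S,6R)-2-hydroxy-5-oxo-7-oxabicyclo[4.1.0]hept-3-en-2-yl]methyl benzoate
Product: 6 [(1S,2S,5S,6S)-2,5-dihydroxy-7-oxabicyclo[4.1.0]hept-3-en-2-yl]methyl benzoate (target locants: 1S,2S,3S,4S; C1-OH, oxirane O and C4-OH all on the β-face)
Conditions: NaBH4 (1.0 equiv), CeCl3·7H2O (1.0 equiv), MeOH, −78 °C
Reagents that add atoms: none
Why: Luche reduction, in which the hard borohydride adds 1,2 to the enone from the α-face, anti to the oxirane C–O bond (Felkin–Anh-type stereoelectronics plus shielding of the β-face by the oxirane O and the C1-OH), so the new C4-OH is β (4S), and ester and oxirane survive at −78 °C.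

Step 5
Reactants: 6 [(1S,2S,5S,6S)-2,5-dihydroxy-7-oxabicyclo[4.1.0]hept-3-en-2-yl]methyl benzoate; 2 benzoic acid
Product: 7 1α-benzoyloxymethyl-3α-benzoyloxycyclohex-5-ene-1β,2β,4β-triol, (1S,2S,3R,4S)
Conditions: PhCO2H (2.0 equiv), Ti(OiPr)4 (1.5 equiv), CH2Cl2, 0 °C to rt; then H2O work-up
Reagents that add atoms: benzoic acid (2), O=C(O)c1ccccc1
Why: Caron–Sharpless-type opening of a 2,3-epoxy alcohol by a carboxylic acid, in which tetravalent titanium binds the β-face alkoxides and the oxirane O and benzoate attacks in SN2 fashion from the α-face at C3, because the path to C2 is blocked by the quaternary C1 and its α-CH2OBz, so inversion gives 3α-OBz (3R) and the retained C2–O bond becomes the 2β-OH (2S).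

## Compound list

1 | 4-hydroxybenzyl alcohol | OCc1ccc(O)cc1 | starting material
2 | benzoic acid | O=C(O)c1ccccc1 | starting material
3 | 4-hydroxybenzyl benzoate | O=C(OCc1ccc(O)cc1)c1ccccc1 | intermediate
4 | (1-hydroxy-4-oxocyclohexa-2,5-dien-1-yl)methyl benzoate (achiral p-quinol) | O=C(OCC1(O)C=CC(=O)C=C1)c1ccccc1 | intermediate
5 | [(1S,2S,6R)-2-hydroxy-5-oxo-7-oxabicyclo[4.1.0]hept-3-en-2-yl]methyl benzoate | O=C(OC[C@@]1(O)C=CC(=O)[C@@H]2O[C@H]12)c1ccccc1 | intermediate
6 | [(1S,2S,5S,6S)-2,5-dihydroxy-7-oxabicyclo[4.1.0]hept-3-en-2-yl]methyl benzoate | O=C(OC[C@@]1(O)C=C[C@H](O)[C@@H]2O[C@H]12)c1ccccc1 | intermediate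
7 | (1S,2S,3R,4S)-1α-benzoyloxymethyl-3α-benzoyloxycyclohex-5-ene-1β,2β,4β-triol | O=C(OC[C@@]1(O)C=C[C@H](O)[C@@H](OC(=O)c2ccccc2)[C@@H]1O)c1ccccc1 | target

## Step count and risk

Total step count: 5. Longest linear sequence: 5 (1 → 3 → 4 → 5 → 6 → 7; benzoic acid 2 enters in steps 1 and 5).

The three steps most likely to fail:

**Step 3 (the proposed new step).**
- Risk: cross-conjugated dienones condense slowly with amines, so conversion may be poor. The enantiotopic alkene selection or the syn/anti ratio may be lower than with simple enones. Bis-epoxide may take too much material.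
- Fallback, known chemistry only, from 4 back to 6: 4 is epoxidised without a chiral catalyst under ordinary Weitz–Scheffer conditions (30% H2O2, cat. benzyltrimethylammonium hydroxide, THF, 0 °C). On p-quinols these conditions are selective for the face of the OH, and they give the racemic syn-epoxy enone F1. Luche reduction as in step 4 gives the racemic all-cis epoxy diol F2. A lipase-catalysed kinetic resolution follows (Amano lipase PS, vinyl acetate, MTBE, 30 °C, stopped just past 50% conversion). By the Kazlauskas rule it should acetylate the (4R)-enantiomer to the 4-O-acetate of the enantiomeric epoxy diol F3. The unreacted (4S)-alcohol 6 is separated by chromatography and continues into step 5.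
- Price: one more step and at most half of the material.

**Step 5.**
- Risk: the C4-OH can also bind titanium and steer benzoate to C2, and the new C3 benzoate can migrate to a neighbouring OH.
- Fallback from 6 back to 7: the secondary C4-OH is silylated selectively (TBSCl, imidazole, DMF, 0 °C; the tertiary C1-OH does not react) to give the 4-O-TBS epoxy alcohol F4. Now only the C1-OH can chelate, the substrate is a plain 2,3-epoxy alcohol with its distal carbon at C3, and migration toward C4 is blocked. PhCO2H and Ti(OiPr)4 in CH2Cl2 then give the 4-O-TBS 3α-benzoate F5. HF·pyridine in THF at 0 °C (non-basic, so no acyl shift) releases 7.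

**Step 2.**
- Risk: the electron-poor CH2OBz group disfavours attack of water at the para carbon, so yields of about 35–50% and ortho or acetate capture are expected.
- Fallback from 3 back to 4: the two-electron iodane oxidation is replaced by a singlet-oxygen dearomatization (O2, rose bengal 2 mol %, green LED, MeCN/H2O, 0 °C, no base). This gives the 4-hydroperoxy dienone F6, which is reduced with Me2S (1.5 equiv, 0 °C) to 4.

## Further compounds

F1 | step 3 | racemic syn-epoxy enone (1:1 mixture of 5 and its enantiomer) | O=C(OC[C@@]1(O)C=CC(=O)[C@@H]2O[C@H]12)c1ccccc1.O=C(OC[C@]1(O)C=CC(=O)[C@H]2O[C@@H]12)c1ccccc1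
F2 | step 3 | racemic all-cis epoxy diol (1:1 mixture of 6 and its enantiomer) | O=C(OC[C@@]1(O)C=C[C@H](O)[C@@H]2O[C@H]12)c1ccccc1.O=C(OC[C@]1(O)C=C[C@@H](O)[C@H]2O[C@@H]12)c1ccccc1
F3 | step 3 | [(1R,2R,5R,6R)-5-acetoxy-2-hydroxy-7-oxabicyclo[4.1.0]hept-3-en-2-yl]methyl benzoate (4-O-acetate of the enantiomer of 6) | O=C(OC[C@]1(O)C=C[C@@H](OC(C)=O)[C@H]2O[C@@H]12)c1ccccc1
F4 | step 5 | 4-O-tert-butyldimethylsilyl ether of 6 | O=C(OC[C@@]1(O)C=C[C@H](O[Si](C)(C)C(C)(C)C)[C@@H]2O[C@H]12)c1ccccc1
F5 | step 5 | 4-O-tert-butyldimethylsilyl ether of 7 | O=C(OC[C@@]1(O)C=C[C@H](O[Si](C)(C)C(C)(C)C)[C@@H](OC(=O)c2ccccc2)[C@@H]1O)c1ccccc1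
F6 | step 2 | (1-hydroperoxy-4-oxocyclohexa-2,5-dien-1-yl)methyl benzoate | O=C(OCC1(OO)C=CC(=O)C=C1)c1ccccc1
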